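The left-handed and right-handed substrates together were charged in excess of the partner, a stoichiometric imbalance that makes the partner the limiting reagent if each product molecule takes one partner, as I assumed.

| setting | amber | ochre | flask |
|---|---|---|---|
| left-handed substrate | 0.80 M | 0.80 M | 0.80 M |
| right-handed substrate | 0.80 M | 0.80 M | 0.80 M |
| partner | 0.48 M | 0.48 M | 0.480 M |
| free catalyst | 4 mM | 8 mM | 4.0 mM |
| remark | the very flask that is asked about, followed so far | run made earlier |  |

- amber (time / h: left-handed product / %): 1.33: 0; 2.00: 2; 4.00: 4; 6.00: 3; 10.0: 5; 15.0: 7
- ochre (time / h: left-handed product / %): 5.00: 2; 10.0: 6; 15.0: 6; 20.0: 10; 25.0: 13; 30.0: 12

(readings scatter by 1.5 percentage points)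

- free catalyst is single-handed; left-handed substrate and right-handed substrate are mirror images of each other, charged as a racemate, each of them at the stated concentration
- no earlier run changes the charge of partner; that part of a forecast is a guess

* apparent order in free catalyst when 5.0% of the left-handed substrate and right-handed substrate together are converted (percent change of the rate of making left-handed product for one percent more free catalyst charged)
* apparent order in partner when 5.0% of the left-handed substrate and right-handed substrate together are converted (percent change of the rate of making left-handed product for one percent more partner charged)

I carried one number, the partner cost: the fraction of the partner charge used per unit fraction of both substrates together converted, 3.33. At the asked conversion it put partner use in the amber flask at 16.7% of the charge. The last ochre reading of left-handed product, 12%, stood for about 40.0% of the partner used in making that product, against about 23.3% at the last amber reading. Straight lines through these two runs therefore spanned different partner depletion, so I did not read their slopes as the effect of the catalyst. With a scatter of 1.5 percentage points, I committed by judgement to about first order in free catalyst and in partner, taking one of each per turnover.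

The forecast gave 0.1 and 0.4, holding that “Doubling the catalyst therefore did nothing measurable”.

The simulation gave 1.0 in free catalyst and 1.2 in partner.

    partner + catalyst intermediate B → free catalyst + right-handed product (k = 3.40 M⁻¹ h⁻¹)
    free catalyst + left-handed substrate ⇌ catalyst intermediate A (K = 0.600 M⁻¹, k = 1400 M⁻¹ h⁻¹)
    left-handed substrate ⇌ right-handed substrate (k = 0.420 h⁻¹)
    partner + catalyst intermediate A → free catalyst + left-handed product (k = 27.0 M⁻¹ h⁻¹)
    free catalyst + right-handed substrate ⇌ catalyst intermediate B (K = 3.00 M⁻¹, k = 290 M⁻¹ h⁻¹)

In the amber flask at 15.6 h, partner was used towards left-handed product 1.6 times as fast as towards right-handed product, a chance of 0.615 at that fork. At 40.0 h the amber left-handed substrate and right-handed substrate stood at 83% and 83% of their charges, and the cost turns their mean into 42.3% of the partner left. Dividing the last ochre reading by that amber chance and multiplying by the cost gives an estimate for ochre of about 65.1% of its partner charge used at 30.0 h.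

(The earlier runs and the new flask stem from a simulated flask with made-up constants; noise was put on by code.)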